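**Retrosynthetic overview**

1. The cis-(2S,3S)-dihydrobenzofuran is made last, by face-selective syn-hydrogenation of the C2=C3 bond of a 2-aryl-3-(hydroxymethyl)benzofuran that already carries the finished furofuran.
2. Furofuran: the C7'–aryl bond comes from Friedel–Crafts C-arylation of a bicyclic lactol with 2,6-dimethoxyphenol (ring B); ring A comes from benzylic C7–O closure of an α-formylated γ-lactone; the lactone (C8 stereocentre) comes from an L-proline cross-aldol of the benzofuran-5-carbaldehyde with methyl 4-oxobutanoate.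
3. 2-Arylbenzofuran-3-carboxylate: C2–H arylation of a benzofuran-3-carboxylate that is built from a salicylaldehyde and ethyl diazoacetate by an acid-triggered 1,2-aryl shift (the arene migrates from the aldehyde carbon to the diazo carbon and so creates the C3–C3a bond), then ring closure.
4. Aromatic pieces: catechol gives 4-bromoguaiacol, which serves twice (central ring and guaiacyl ring); resorcinol gives 2,6-dimethoxyphenol.
5. Ring order: benzofuran, then γ-lactone, then ring A, then ring B, then dihydrobenzofuran.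

Assumption: the SMILES is read as the exo,exo (7S,8R,7'S,8'R) furofuran of the pinoresinol type carrying a cis-(2S,3S)-2-aryl-3-(hydroxymethyl)-2,3-dihydrobenzofuran; solvents, catalysts and commodity reagents are bought.

Notation: lignan locants C7/C8/C9 are on the benzofuran side and C7'/C8'/C9' on the syringyl side. Ring A is C7–O–C9'–C8'–C8 and ring B is C7'–O–C9–C8–C8'. BF is the 3-(ethoxycarbonyl)-7-methoxy-2-[3-methoxy-4-(pivaloyloxy)phenyl]-1-benzofuran-5-yl group.

**Route**

Step 1
Reactants: 1 catechol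
Product: 2 guaiacol (2-methoxyphenol)
Conditions: MeI (1.0 equiv), K2CO3 (1.0 equiv), acetone, reflux
Reagents that add atoms: iodomethane, CI
Why: Williamson mono-O-methylation with limiting electrophile; guaiacol is separated from catechol and veratrole by base extraction and distillation.

Step 2
Reactants: 2 guaiacol
Product: 3 4-bromo-2-methoxyphenol
Conditions: NBS (1.0 equiv), MeCN, 0 °C → rt
Reagents that add atoms: N-bromosuccinimide, O=C1CCC(=O)N1Br
Why: electrophilic aromatic bromination in which the free OH out-directs OMe, so bromine enters para to OH.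

Step 3
Reactants: 3 4-bromo-2-methoxyphenol
Product: 4 4-bromo-2-methoxyphenyl pivalate
Conditions: t-BuCOCl, Et3N, DMAP (cat.), CH2Cl2, 0 °C → rt
Reagents that add atoms: pivaloyl chloride, CC(C)(C)C(Cl)=O
Why: O-acylation; the pivalate masks the phenol through the palladium, base and acid steps and falls off in the hydride reduction of step 15.

Step 4
Reactants: 3 4-bromo-2-methoxyphenol
Product: 5 5-bromo-2-hydroxy-3-methoxybenzaldehyde
Conditions: MgCl2, Et3N, (CH2O)n, MeCN, reflux; aq. HCl work-up
Reagents that add atoms: paraformaldehyde (reacts as formaldehyde), C=O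
Why: magnesium-phenoxide-directed ortho-formylation (Casnati–Skattebøl) at the only free ortho position; a second formaldehyde takes up the hydride.

Step 5
Reactants: 5 5-bromo-2-hydroxy-3-methoxybenzaldehyde; 6 ethyl diazoacetate
Product: 8 ethyl 5-bromo-7-methoxy-1-benzofuran-3-carboxylate, via hemiacetal 7 (not isolated)
Conditions: HBF4·OEt2 (10 mol%), CH2Cl2, rt; then conc. H2SO4, rt
Reagents that add atoms: none
Why: acid-catalysed aldehyde–diazoacetate homologation with 1,2-aryl shift (Roskamp/Tiffeneau–Demjanov-type semipinacol): the diazo carbon adds to the protonated aldehyde, the electron-rich arene migrates to the diazonium carbon as N2 leaves and thereby forms the future C3–C3a bond, the free phenol closes onto the released formyl group, and H2SO4 dehydrates the hemiacetal to the benzofuran.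

Step 6
Reactants: 8 ethyl 5-bromo-7-methoxy-1-benzofuran-3-carboxylate
Product: 9 ethyl 5-formyl-7-methoxy-1-benzofuran-3-carboxylate
Conditions: Pd(OAc)2 (1 mol%), P(1-adamantyl)2(n-Bu) (3 mol%), TMEDA, CO/H2 (1:1, 5 bar), toluene, 100 °C
Reagents that add atoms: carbon monoxide, [C-]#[O+]
Why: palladium-catalysed reductive carbonylation (formylation) of an aryl bromide; it tolerates the ester and installs the carbon that becomes C7.

Step 7
Reactants: 9 ethyl 5-formyl-7-methoxy-1-benzofuran-3-carboxylate; 4 4-bromo-2-methoxyphenyl pivalate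
Product: 10 ethyl 5-formyl-7-methoxy-2-[3-methoxy-4-(pivaloyloxy)phenyl]-1-benzofuran-3-carboxylate
Conditions: Pd(OAc)2 (5 mol%), PCy3·HBF4 (10 mol%), t-BuCO2H (30 mol%), K2CO3, DMA, 100 °C
Reagents that add atoms: none
Why: direct C–H arylation by concerted metalation–deprotonation at C2, the only furan C–H, which is acidified by the ring oxygen and the 3-ester.

Step 8
Reactants: 10 ethyl 5-formyl-7-methoxy-2-[3-methoxy-4-(pivaloyloxy)phenyl]-1-benzofuran-3-carboxylate; 11 methyl 4-oxobutanoate
Product: 14 (4R)-4-[(R)-hydroxy(BF)methyl]oxolan-2-one, via aldol aldehyde 12 (not isolated), via diol ester 13 (not isolated)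
Conditions: 11 (3 equiv), L-proline (30 mol%), DMF, 4 °C; then NaBH4, MeOH, −20 °C; then PPTS (cat.), CH2Cl2, rt
Reagents that add atoms: none
Why: L-proline enamine cross-aldol (Houk–List transition state) in which the (E)-enamine of 11 adds to the aldehyde and fixes C8 (S in 12, the later 8R); the anti carbinol C7 (R) and any syn epimer are both carried on because C7 is reset in step 9; NaBH4 then reduces the aldehyde and the primary alcohol lactonises.

Step 9
Reactants: 14 (4R)-4-[(R)-hydroxy(BF)methyl]oxolan-2-one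
Product: 16 (3aR,4S)-4-BF-3a,4-dihydro-1H,3H-furo[3,4-c]furan-1-one, via hydroxymethylene lactone 15 (not isolated)
Conditions: LiN(i-Pr)2 (2.5 equiv), THF, −78 °C; HCO2CH2CF3, −78 → 0 °C; AcOH; then TsOH·H2O (20 mol%), 4 Å MS, CH2Cl2, 40 °C
Reagents that add atoms: 2,2,2-trifluoroethyl formate, O=COCC(F)(F)F
Why: Claisen formylation of the lactone dianion followed by acid-mediated cyclodehydration; the benzylic C7–O bond ionises reversibly (also after a first closure, since the enol-ether oxygen is a vinylogous carboxylate leaving group) and recloses with the aryl anti to C9 (allylic 1,3-strain in the cation, more stable 2,3-trans dihydrofuran), so both C7 epimers converge on 7S.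

Step 10
Reactants: 16 (3aR,4S)-4-BF-3a,4-dihydro-1H,3H-furo[3,4-c]furan-1-one
Product: 17 (3aR,4S,6aR)-4-BF-tetrahydro-1H,3H-furo[3,4-c]furan-1-one
Conditions: H2 (1 atm), Rh/Al2O3 (5 wt%), EtOAc, rt
Reagents that add atoms: none
Why: heterogeneous syn-hydrogenation of the push–pull enol ether from the convex face (the side of H8) gives the strain-free cis-fused bicycle and sets C8' (R); the aromatic, tetrasubstituted benzofuran C2=C3 bond is untouched at 1 atm and rhodium spares the benzylic C–O bond.

Step 11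
Reactants: 17 (3aR,4S,6aR)-4-BF-tetrahydro-1H,3H-furo[3,4-c]furan-1-one
Product: 18 (3aR,4S,6aR)-4-BF-tetrahydro-1H,3H-furo[3,4-c]furan-1-ol (anomer mixture)
Conditions: disiamylborane, Sia2BH (2.5 equiv), THF, 0 °C → rt; pH 7 buffer
Reagents that add atoms: none
Why: chemoselective lactone-to-lactol reduction by a hindered dialkylborane, which stops at the lactol and leaves the ethyl ester and the aryl pivalate alone.

Step 12
Reactants: 19 resorcinol
Product: 20 1,3-dimethoxybenzene
Conditions: MeI (2.5 equiv), K2CO3, acetone, reflux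
Reagents that add atoms: iodomethane, CI
Why: exhaustive Williamson O-methylation.

Step 13
Reactants: 20 1,3-dimethoxybenzene
Product: 21 2,6-dimethoxyphenol
Conditions: n-BuLi, TMEDA, Et2O, 0 °C → rt; B(OMe)3, −78 °C → rt; then H2O2 (30%), AcOH, 0 °C
Reagents that add atoms: hydrogen peroxide, OO
Why: directed ortho-lithiation at the carbon flanked by both methoxy groups, borylation and oxidative C–B to C–O conversion.

Step 14
Reactants: 18 (3aR,4S,6aR)-4-BF-tetrahydro-1H,3H-furo[3,4-c]furan-1-ol; 21 2,6-dimethoxyphenol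
Product: 22 ethyl 5-[(1S,3aR,4S,6aR)-4-(4-hydroxy-3,5-dimethoxyphenyl)tetrahydro-1H,3H-furo[3,4-c]furan-1-yl]-7-methoxy-2-[3-methoxy-4-(pivaloyloxy)phenyl]-1-benzofuran-3-carboxylate
Conditions: 21 (3 equiv), Amberlyst-15, 4 Å MS, MeCN, 40 °C, stopped at full conversion
Reagents that add atoms: none
Why: Friedel–Crafts C-arylation of the lactol-derived oxocarbenium ion (aryl C-glycosylation type, as practised on samin-type lactols); the phenol reacts at its only free activated carbon (para to OH) and approaches the convex face of the cis-fused bicycle, which places the aryl exo and sets C7' (S).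

Step 15
Reactants: 22 ethyl 5-[(1S,3aR,4S,6aR)-4-(4-hydroxy-3,5-dimethoxyphenyl)tetrahydro-1H,3H-furo[3,4-c]furan-1-yl]-7-methoxy-2-[3-methoxy-4-(pivaloyloxy)phenyl]-1-benzofuran-3-carboxylate
Product: 23 4-[(1S,3aR,4S,6aR)-4-[3-(hydroxymethyl)-2-(4-hydroxy-3-methoxyphenyl)-7-methoxy-1-benzofuran-5-yl]tetrahydro-1H,3H-furo[3,4-c]furan-1-yl]-2,6-dimethoxyphenol
Conditions: i-Bu2AlH (8 equiv), CH2Cl2/THF, −78 → 0 °C; aq. KNaC4H4O6 work-up
Reagents that add atoms: none
Why: hydride reduction of the ester to the primary alcohol with reductive cleavage of the aryl pivalate in the same operation; the neutral tartrate work-up protects the acid-sensitive benzofuranylmethanol.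

Step 16
Reactants: 23 4-[(1S,3aR,4S,6aR)-4-[3-(hydroxymethyl)-2-(4-hydroxy-3-methoxyphenyl)-7-methoxy-1-benzofuran-5-yl]tetrahydro-1H,3H-furo[3,4-c]furan-1-yl]-2,6-dimethoxyphenol
Product: 24 4-[(1S,3aR,4S,6aR)-4-[(2S,3S)-3-(hydroxymethyl)-2-(4-hydroxy-3-methoxyphenyl)-7-methoxy-2,3-dihydro-1-benzofuran-5-yl]tetrahydro-1H,3H-furo[3,4-c]furan-1-yl]-2,6-dimethoxyphenol (CNP0126146.1)
Conditions: Ru(cod)(2-methylallyl)2 (5 mol%), (R,R)-SINpEt·HBF4 (10 mol%; SINpEt = 1,3-bis[1-(1-naphthyl)ethyl]imidazolidin-2-ylidene), KOt-Bu (10 mol%), toluene, 70 °C (catalyst pre-formation); then 23, H2 (60 bar), toluene/t-AmOH, 40 °C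
Reagents that add atoms: none
Why: Proposed new method: the furan C2=C3 bond of a benzofuran has little aromatic stabilisation and Ru–NHC hydrides add H2 across it from one face; here the 3-CH2OH group (as a Ru-bound alkoxide) is expected to anchor the substrate so that both hydrogens arrive syn on one face of the tetrasubstituted C2=C3 bond, which makes H2 and H3 cis (aryl and CH2OH cis), while the C2-symmetric chiral NHC pocket, not the remote furofuran, selects the face that gives 2S,3S (the ligand antipode is exchanged if the first run gives 2R,3R); closest known reaction types are the Ru–NHC-catalysed enantioselective hydrogenation of 2-substituted benzofurans and the hydroxyl-directed homogeneous hydrogenation of allylic alcohols, and what is new is the fully substituted, hydroxymethyl-bearing benzofuran in an unprotected polyphenol.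

**Compound list**

1 | catechol | Oc1ccccc1O | starting material
2 | guaiacol (2-methoxyphenol) | COc1ccccc1O | intermediate
3 | 4-bromo-2-methoxyphenol | COc1cc(Br)ccc1O | intermediate
4 | 4-bromo-2-methoxyphenyl pivalate | COc1cc(Br)ccc1OC(=O)C(C)(C)C | intermediate
5 | 5-bromo-2-hydroxy-3-methoxybenzaldehyde | COc1cc(Br)cc(C=O)c1O | intermediate
6 | ethyl diazoacetate | CCOC(=O)C=[N+]=[N-] | starting material
7 | ethyl 5-bromo-2-hydroxy-7-methoxy-2,3-dihydro-1-benzofuran-3-carboxylate (hemiacetal, diastereomer mixture, not isolated) | CCOC(=O)C1C(O)Oc2c(OC)cc(Br)cc12 | intermediate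
8 | ethyl 5-bromo-7-methoxy-1-benzofuran-3-carboxylate | CCOC(=O)c1coc2c(OC)cc(Br)cc12 | intermediate
9 | ethyl 5-formyl-7-methoxy-1-benzofuran-3-carboxylate | CCOC(=O)c1coc2c(OC)cc(C=O)cc12 | intermediate
10 | ethyl 5-formyl-7-methoxy-2-[3-methoxy-4-(pivaloyloxy)phenyl]-1-benzofuran-3-carboxylate | CCOC(=O)c1c(-c2ccc(OC(=O)C(C)(C)C)c(OC)c2)oc2c(OC)cc(C=O)cc12 | intermediate
11 | methyl 4-oxobutanoate | COC(=O)CCC=O | starting material
12 | methyl (3S,4R)-4-BF-3-formyl-4-hydroxybutanoate (aldol aldehyde, not isolated) | COC(=O)C[C@H](C=O)[C@@H](O)c1cc(OC)c2oc(-c3ccc(OC(=O)C(C)(C)C)c(OC)c3)c(C(=O)OCC)c2c1 | intermediate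
13 | methyl (3R,4R)-4-BF-4-hydroxy-3-(hydroxymethyl)butanoate (diol ester, not isolated) | COC(=O)C[C@H](CO)[C@@H](O)c1cc(OC)c2oc(-c3ccc(OC(=O)C(C)(C)C)c(OC)c3)c(C(=O)OCC)c2c1 | intermediate
14 | (4R)-4-[(R)-hydroxy(BF)methyl]oxolan-2-one | O=C1C[C@H](CO1)[C@@H](O)c1cc(OC)c2oc(-c3ccc(OC(=O)C(C)(C)C)c(OC)c3)c(C(=O)OCC)c2c1 | intermediate
15 | (4R)-4-[(R)-hydroxy(BF)methyl]-3-(hydroxymethylidene)oxolan-2-one (enol of the α-formyl lactone, not isolated) | O=C1OC[C@H]([C@@H](O)c2cc(OC)c3oc(-c4ccc(OC(=O)C(C)(C)C)c(OC)c4)c(C(=O)OCC)c3c2)C1=CO | intermediate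
16 | (3aR,4S)-4-BF-3a,4-dihydro-1H,3H-furo[3,4-c]furan-1-one (ring A enol ether fused to the lactone; 7S,8R) | O=C1OC[C@H]2C1=CO[C@@H]2c1cc(OC)c2oc(-c3ccc(OC(=O)C(C)(C)C)c(OC)c3)c(C(=O)OCC)c2c1 | intermediate
17 | (3aR,4S,6aR)-4-BF-tetrahydro-1H,3H-furo[3,4-c]furan-1-one (cis-fused, aryl exo) | O=C1OC[C@H]2[C@@H]1CO[C@@H]2c1cc(OC)c2oc(-c3ccc(OC(=O)C(C)(C)C)c(OC)c3)c(C(=O)OCC)c2c1 | intermediate
18 | (3aR,4S,6aR)-4-BF-tetrahydro-1H,3H-furo[3,4-c]furan-1-ol (lactol, anomer mixture) | OC1OC[C@H]2[C@@H]1CO[C@@H]2c1cc(OC)c2oc(-c3ccc(OC(=O)C(C)(C)C)c(OC)c3)c(C(=O)OCC)c2c1 | intermediate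
19 | resorcinol | Oc1cccc(O)c1 | starting material
20 | 1,3-dimethoxybenzene | COc1cccc(OC)c1 | intermediate
21 | 2,6-dimethoxyphenol | COc1cccc(OC)c1O | intermediate
22 | ethyl 5-[(1S,3aR,4S,6aR)-4-(4-hydroxy-3,5-dimethoxyphenyl)tetrahydro-1H,3H-furo[3,4-c]furan-1-yl]-7-methoxy-2-[3-methoxy-4-(pivaloyloxy)phenyl]-1-benzofuran-3-carboxylate | CCOC(=O)c1c(-c2ccc(OC(=O)C(C)(C)C)c(OC)c2)oc2c(OC)cc(cc12)[C@H]1OC[C@H]2[C@@H]1CO[C@@H]2c1cc(OC)c(O)c(OC)c1 | intermediate
23 | 4-[(1S,3aR,4S,6aR)-4-[3-(hydroxymethyl)-2-(4-hydroxy-3-methoxyphenyl)-7-methoxy-1-benzofuran-5-yl]tetrahydro-1H,3H-furo[3,4-c]furan-1-yl]-2,6-dimethoxyphenol | OCc1c(-c2ccc(O)c(OC)c2)oc2c(OC)cc(cc12)[C@H]1OC[C@H]2[C@@H]1CO[C@@H]2c1cc(OC)c(O)c(OC)c1 | intermediate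
24 | 4-[(1S,3aR,4S,6aR)-4-[(2S,3S)-3-(hydroxymethyl)-2-(4-hydroxy-3-methoxyphenyl)-7-methoxy-2,3-dihydro-1-benzofuran-5-yl]tetrahydro-1H,3H-furo[3,4-c]furan-1-yl]-2,6-dimethoxyphenol (CNP0126146.1) | COc1cc([C@H]2Oc3c(OC)cc([C@H]4OC[C@H]5[C@@H]4CO[C@@H]5c4cc(OC)c(O)c(OC)c4)cc3[C@H]2CO)ccc1O | target

**Totals and weak points**

Total step count: 16. Longest linear sequence: 13 steps (1, 2, 4, 5, 6, 7, 8, 9, 10, 11, 14, 15, 16); steps 3, 12 and 13 are side branches.

The three steps most likely to fail are steps 16, 14 and 9.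

Step 16 is the proposed new hydrogenation. The catalyst may be slowed by the two free phenols, may give low face selectivity on a tetrasubstituted C2=C3 bond, or may cause hydrogenolysis of the ionisable CH2OH group. The fallback uses known chemistry and gives up catalyst control. It sets out from 23: heterogeneous syn-hydrogenation (H2, 4 bar, Rh/Al2O3, EtOAc/MeOH, rt) reduces the benzofuran to the two cis-dihydrobenzofurans only. Because the furofuran is already single-handed, these are diastereomers, namely 24 and the (2R,3R)-cis-dihydrobenzofuran diastereomer F1, and they are separated by preparative HPLC. The fallback comes back to the route at 24, at the cost of about half the material.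

Step 14 may suffer from acid epimerisation at C7' of the very electron-rich product (and at C7), or may stall at the O-aryl acetal. The fallback replaces the one-pot solid-acid arylation by a stepwise, low-temperature O-glycosylation and O-to-C migration. It sets out from 18: Cl3CCN with catalytic DBU in CH2Cl2 gives the lactol trichloroacetimidate F2. F2 and 21 with TMSOTf (10 mol%) at −60 °C give the O-(2,6-dimethoxyphenyl) acetal F3. Warming F3 to −10 °C brings about the Lewis-acid O-to-C (Fries-type) rearrangement to the para carbon on the convex face. The fallback comes back to the route at 22.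

Step 9 may give incomplete equilibration at C7, or may erode C8 through elimination to the styrene and re-protonation under the acid. The fallback replaces the acid-mediated, stereoconvergent closure by a stereospecific displacement. It sets out from 14, after chromatographic removal of any syn-aldol-derived epimer. The formylation is run as in the route, but the hydroxymethylene lactone 15 is isolated. Treating 15 with PPh3 and diisopropyl azodicarboxylate in THF at 0 °C (Mitsunobu etherification) lets the acidic enol oxygen displace the activated benzylic alcohol with inversion, turning the 7R carbinol into the 7S ring A ether. The fallback comes back to the route at 16 and forms no compound outside the list (F0).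

**Further compounds**

F1 | step 16 | 4-[(1S,3aR,4S,6aR)-4-[(2R,3R)-3-(hydroxymethyl)-2-(4-hydroxy-3-methoxyphenyl)-7-methoxy-2,3-dihydro-1-benzofuran-5-yl]tetrahydro-1H,3H-furo[3,4-c]furan-1-yl]-2,6-dimethoxyphenol | COc1cc([C@@H]2Oc3c(OC)cc([C@H]4OC[C@H]5[C@@H]4CO[C@@H]5c4cc(OC)c(O)c(OC)c4)cc3[C@@H]2CO)ccc1O
F2 | step 14 | (3aR,4S,6aR)-4-BF-tetrahydro-1H,3H-furo[3,4-c]furan-1-yl 2,2,2-trichloroacetimidate (anomer mixture) | ClC(Cl)(Cl)C(=N)OC1OC[C@H]2[C@@H]1CO[C@@H]2c1cc(OC)c2oc(-c3ccc(OC(=O)C(C)(C)C)c(OC)c3)c(C(=O)OCC)c2c1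
F3 | step 14 | (3aR,4S,6aR)-4-BF-1-(2,6-dimethoxyphenoxy)tetrahydro-1H,3H-furo[3,4-c]furan (O-aryl acetal, anomer mixture) | COc1cccc(OC)c1OC1OC[C@H]2[C@@H]1CO[C@@H]2c1cc(OC)c2oc(-c3ccc(OC(=O)C(C)(C)C)c(OC)c3)c(C(=O)OCC)c2c1
F0 | step 9 | none | none
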